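**Retrosynth­etic overview**
1. Target 12 ⇒ hexadecamethyl ether 11 by global O-demethylation. Ring letters: A/F are the outer 2,4,6-trioxyphenyl rings, B/D the inner rings that carry the ether oxygen, C the central ring, E the 3,4,5-trioxyphenoxy ring.
2. 11 ⇒ dibromide 9 + two molecules of phenol 6, cutting both C–O bonds B–O–C and D–O–C in one two-fold copper-catalysed etherification (the key, new step).
3. 9 ⇒ phenol 7 + boronic acid 8, cutting the C–O bond E–O–C (Chan–Lam).
4. 6 ⇒ biaryl 3 by C–H lithiation/borylation/oxidation (C–O); 3 ⇒ two molecules of 1 by oxidative homocoupling (C–C).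
5. No ring is built; all six benzene rings are bought. Order of assembly: A–B (= F–D) biaryl, then E–O–C, then B–O–C–O–D, then deprotection.

Assumption: the target has no stereocentre and no configurationally stable axis (the outer rings are symmetric about the biaryl bonds), so it is achiral and no stereocontrol is needed; methyl ethers are the only protecting group.

**Step 1**
Reactants: 1 1,3,5-trimethoxybenzene (2 equiv)
Product: 3 2,2',4,4',6,6'-hexamethoxy-1,1'-biphenyl, via 2,4,6-trimethoxyphenyllithium 2 (not isolated)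
Conditions: n-BuLi (1.05 equiv per 1), THF, 0 °C → rt, 2 h; then anhydrous CuCl2 (1.1 equiv per 1), −78 °C → rt, 12 h
Reagents that add atoms: n-butyllithium [Li]CCCC (lithium of intermediate 2 only)
Why: Directed ortho-lithiation of each molecule of 1 between two methoxy groups gives 2, and oxidative homocoupling of two molecules of this aryllithium by CuCl2 (divalent copper reduced to monovalent copper through an arylcopper species; 2 ArLi + 2 CuCl2 → Ar–Ar + 2 CuCl + 2 LiCl) forms the tetra-ortho-substituted biaryl bond of rings A–B (= F–D); no stereocentre arises because both rings are symmetric about the axis.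

**Step 2**
Reactants: 3 2,2',4,4',6,6'-hexamethoxy-1,1'-biphenyl
Product: 6 2,2',4,4',6,6'-hexamethoxybiphenyl-3-ol, via 3-lithiohexamethoxybiphenyl 4 (not isolated), via arylboronic acid dimethyl ester 5 (not isolated)
Conditions: n-BuLi (0.9 equiv), THF, 0 °C → rt, 2 h; B(OMe)3 (1.5 equiv), −78 °C → rt; then 30% H2O2, AcOH, 0 °C → rt (unreacted 3 recovered and recycled)
Reagents that add atoms: hydrogen peroxide OO (oxygen of 6); trimethyl borate COB(OC)OC (boron and two methoxy groups of intermediate 5 only); n-butyllithium [Li]CCCC (lithium of intermediate 4 only)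
Why: All four aromatic C–H bonds of 3 are equivalent and each lies between two methoxy groups, so directed ortho-metalation with slightly less than one equivalent of base gives mono-lithio species 4, which is trapped as boronate 5 and oxidised with retention at carbon (lithiation–borylation–oxidation) to the phenol whose oxygen becomes the ether oxygen on ring B; no stereocentre.

**Step 3**
Reactants: 7 2,6-dibromo-4-methoxyphenol; 8 (3,4,5-trimethoxyphenyl)boronic acid (2.5 equiv)
Product: 9 1,3-dibromo-5-methoxy-2-(3,4,5-trimethoxyphenoxy)benzene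
Conditions: Cu(OAc)2 (2.0 equiv), pyridine (5 equiv), 4 Å MS, CH2Cl2, rt, 48 h
Reagents that add atoms: none
Why: Chan–Lam (Chan–Evans–Lam) O-arylation, in which 8 transmetalates to the divalent copper phenoxide of 7, oxidation to trivalent copper and C–O reductive elimination join ring E to ring C at room temperature; the coupling tolerates 2,6-dihalophenols and leaves both C–Br bonds untouched; no stereocentre.

**Step 4**
Reactants: 6 2,2',4,4',6,6'-hexamethoxybiphenyl-3-ol (2.6 equiv); 9 1,3-dibromo-5-methoxy-2-(3,4,5-trimethoxyphenoxy)benzene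
Product: 11 5-methoxy-1,3-bis[(2,2',4,4',6,6'-hexamethoxybiphenyl-3-yl)oxy]-2-(3,4,5-trimethoxyphenoxy)benzene, via mono-etherified bromide 10 (not isolated)
Conditions: CuI (20 mol%), picolinic acid (40 mol%), K3PO4 (4 equiv), DMSO, 110 °C, Ar, 36 h
Reagents that add atoms: none
Why: Proposed new method: a one-pot two-fold copper-catalysed Ullmann-type etherification that places two 2,6-dimethoxy-flanked aryloxy groups on both carbons next to an existing aryloxy group (1,3-dibromo-2-aryloxyarene → 1,2,3-tris(aryloxy)arene), expected to work because the small, anionic picolinate-bound monovalent copper aryloxide of 6 inserts into a C–Br bond that has only one ortho substituent (true for 9 and again for 10), the trivalent copper aryl aryloxide then forms the C–O bond by fast reductive elimination, and copper, unlike palladium, does not divert the aryl–metal species into C–H arylation of ring E (dibenzofuran); closest known reaction type: ligand-accelerated Ullmann diaryl ether synthesis (CuI/picolinic acid or CuI/oxalamide coupling of one ortho-substituted aryl bromide with one ortho-substituted phenol), to my knowledge not yet shown as a two-fold coupling on this substrate class; no stereocentre is formed.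

**Step 5**
Reactants: 11 5-methoxy-1,3-bis[(2,2',4,4',6,6'-hexamethoxybiphenyl-3-yl)oxy]-2-(3,4,5-trimethoxyphenoxy)benzene
Product: 12 4-(3,4,5-trihydroxyphenoxy)-3,5-bis[(2,2',4,4',6,6'-hexahydroxybiphenyl-3-yl)oxy]phenol (CNP0279880.0)
Conditions: BBr3 (48 equiv), CH2Cl2, −78 °C → rt, 36 h, Ar; then H2O, 0 °C; Sephadex LH-20 (MeOH) under Ar
Reagents that add atoms: none
Why: Exhaustive Lewis-acid O-demethylation, in which BBr3 binds each of the sixteen aryl methyl ether oxygens and bromide removes the methyl group as MeBr while diaryl ether and biaryl bonds stay inert, and hydrolysis of the aryl borates frees the sixteen phenols of the achiral target.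

**Compound list**
1 | 1,3,5-trimethoxybenzene | COc1cc(OC)cc(OC)c1 | starting material
2 | (2,4,6-trimethoxyphenyl)lithium | [Li]c1c(OC)cc(OC)cc1OC | intermediate
3 | 2,2',4,4',6,6'-hexamethoxy-1,1'-biphenyl | COc1cc(OC)c(-c2c(OC)cc(OC)cc2OC)c(OC)c1 | intermediate
4 | (2,2',4,4',6,6'-hexamethoxybiphenyl-3-yl)lithium | [Li]c1c(OC)cc(OC)c(-c2c(OC)cc(OC)cc2OC)c1OC | intermediate
5 | dimethyl (2,2',4,4',6,6'-hexamethoxybiphenyl-3-yl)boronate | COB(OC)c1c(OC)cc(OC)c(-c2c(OC)cc(OC)cc2OC)c1OC | intermediate
6 | 2,2',4,4',6,6'-hexamethoxybiphenyl-3-ol | Oc1c(OC)cc(OC)c(-c2c(OC)cc(OC)cc2OC)c1OC | intermediate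
7 | 2,6-dibromo-4-methoxyphenol | Oc1c(Br)cc(OC)cc1Br | starting material
8 | (3,4,5-trimethoxyphenyl)boronic acid | OB(O)c1cc(OC)c(OC)c(OC)c1 | starting material
9 | 1,3-dibromo-5-methoxy-2-(3,4,5-trimethoxyphenoxy)benzene | COc1cc(Br)c(Oc2cc(OC)c(OC)c(OC)c2)c(Br)c1 | intermediate
10 | 1-bromo-3-[(2,2',4,4',6,6'-hexamethoxybiphenyl-3-yl)oxy]-5-methoxy-2-(3,4,5-trimethoxyphenoxy)benzene | COc1cc(Br)c(Oc2cc(OC)c(OC)c(OC)c2)c(Oc2c(OC)cc(OC)c(-c3c(OC)cc(OC)cc3OC)c2OC)c1 | intermediate
11 | 5-methoxy-1,3-bis[(2,2',4,4',6,6'-hexamethoxybiphenyl-3-yl)oxy]-2-(3,4,5-trimethoxyphenoxy)benzene (hexadecamethyl ether of the target) | COc1cc(OC)c(-c2c(OC)cc(OC)c(Oc3cc(OC)cc(Oc4c(OC)cc(OC)c(-c5c(OC)cc(OC)cc5OC)c4OC)c3Oc3cc(OC)c(OC)c(OC)c3)c2OC)c(OC)c1 | intermediate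
12 | 4-(3,4,5-trihydroxyphenoxy)-3,5-bis[(2,2',4,4',6,6'-hexahydroxybiphenyl-3-yl)oxy]phenol | Oc1cc(O)c(-c2c(O)cc(O)c(Oc3cc(O)cc(Oc4c(O)cc(O)c(-c5c(O)cc(O)cc5O)c4O)c3Oc3cc(O)c(O)c(O)c3)c2O)c(O)c1 | target

**Totals**
Total step count: 5.
Longest linear sequence: 4 steps (1 → 3 → 6 → 11 → 12; steps 1, 2, 4 and 5). Step 3 runs in parallel.

**Three steps most likely to fail**

Step 4 (proposed new two-fold etherification). The reaction may stall at mono-ether 10 or lose the second bromine by hydrodebromination. The fallback uses only known chemistry, sets out from phenol 6 and comes back at 11. Phenol 6 (2.2 equiv) is reacted with commercial 1,3-difluoro-5-methoxy-2-nitrobenzene (COc1cc(F)c([N+](=O)[O-])c(F)c1) in a two-fold SNAr (K2CO3, DMF, 80 °C), where the nitro group activates both ortho fluorides, to give 1,3-bis[(2,2',4,4',6,6'-hexamethoxybiphenyl-3-yl)oxy]-5-methoxy-2-nitrobenzene F1. Hydrogenation (H2, Pd/C, EtOAc/EtOH, rt) gives 2,6-bis[(2,2',4,4',6,6'-hexamethoxybiphenyl-3-yl)oxy]-4-methoxyaniline F2. Diazotisation (NaNO2, H2SO4, aqueous AcOH, 0 °C) and hydroxydediazoniation (Cu2O, Cu(NO3)2, H2O, rt) give 2,6-bis[(2,2',4,4',6,6'-hexamethoxybiphenyl-3-yl)oxy]-4-methoxyphenol F3; the ortho positions of rings B and D carry methoxy groups, which blocks Pschorr-type closure to a dibenzofuran. Chan–Lam coupling of this phenol with boronic acid 8 under the conditions of step 3 then installs ring E and gives 11.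

Step 5 (sixteen-fold demethylation and isolation of an air-sensitive hexadecaphenol). Partly methylated material or oxidation of the 1,2,3-trioxygenated rings during purification can spoil the isolation. The fallback sets out from 11 and comes back at 12 by a capture-and-release approach. 11 is demethylated with BBr3 as before, and the crude phenol is not purified but peracetylated at once (Ac2O, pyridine, DMAP cat., rt) to the hexadecaacetate of the target F4, which is air-stable and can be purified on silica. Acid methanolysis (HCl generated from AcCl in dry MeOH, rt, Ar) then releases 12 without exposing it to base.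

Step 3 (Chan–Lam coupling of a 2,6-dibromophenol). The doubly ortho-substituted, weakly nucleophilic phenol may couple slowly while the boronic acid is consumed by homocoupling. The fallback sets out from 7 (and uses 1) and comes back at 9, with a hypervalent iodine electrophile in place of the boronic acid. Commercial 5-iodo-1,2,3-trimethoxybenzene (COc1cc(I)cc(OC)c1OC) is oxidised (mCPBA, TsOH·H2O, MeCN, 55 °C) and the resulting aryl-λ3-iodane is trapped with compound 1 to give (3,4,5-trimethoxyphenyl)(2,4,6-trimethoxyphenyl)iodonium tosylate F5. Metal-free O-arylation of 7 with this salt (K2CO3, toluene, 60 °C) transfers the 3,4,5-trimethoxyphenyl group, the 2,4,6-trimethoxyphenyl group acting as the non-transferred ligand, and gives 9; the same reaction type is used to make polybrominated diphenyl ethers from bromophenols.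

**Further compounds**
F1 | step 4 | 1,3-bis[(2,2',4,4',6,6'-hexamethoxybiphenyl-3-yl)oxy]-5-methoxy-2-nitrobenzene | COc1cc(Oc2c(OC)cc(OC)c(-c3c(OC)cc(OC)cc3OC)c2OC)c([N+](=O)[O-])c(Oc2c(OC)cc(OC)c(-c3c(OC)cc(OC)cc3OC)c2OC)c1
F2 | step 4 | 2,6-bis[(2,2',4,4',6,6'-hexamethoxybiphenyl-3-yl)oxy]-4-methoxyaniline | COc1cc(Oc2c(OC)cc(OC)c(-c3c(OC)cc(OC)cc3OC)c2OC)c(N)c(Oc2c(OC)cc(OC)c(-c3c(OC)cc(OC)cc3OC)c2OC)c1
F3 | step 4 | 2,6-bis[(2,2',4,4',6,6'-hexamethoxybiphenyl-3-yl)oxy]-4-methoxyphenol | COc1cc(Oc2c(OC)cc(OC)c(-c3c(OC)cc(OC)cc3OC)c2OC)c(O)c(Oc2c(OC)cc(OC)c(-c3c(OC)cc(OC)cc3OC)c2OC)c1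
F4 | step 5 | hexadecaacetate of the target (all sixteen phenols as acetates) | CC(=O)Oc1cc(OC(C)=O)c(-c2c(OC(C)=O)cc(OC(C)=O)c(Oc3cc(OC(C)=O)cc(Oc4c(OC(C)=O)cc(OC(C)=O)c(-c5c(OC(C)=O)cc(OC(C)=O)cc5OC(C)=O)c4OC(C)=O)c3Oc3cc(OC(C)=O)c(OC(C)=O)c(OC(C)=O)c3)c2OC(C)=O)c(OC(C)=O)c1
F5 | step 3 | (3,4,5-trimethoxyphenyl)(2,4,6-trimethoxyphenyl)iodonium 4-methylbenzenesulfonate | COc1cc(OC)c([I+]c2cc(OC)c(OC)c(OC)c2)c(OC)c1.Cc1ccc(cc1)S(=O)(=O)[O-]
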